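The readings are calculated on assumed constants, and the scatter is random.

1. Don't trust a closed balance. In the theta run, starting material and target sum to 101% at the last reading, yet that sum contains no reading of the coupling partner or the second substrate.

- theta: starting material 0.53 M; coupling partner 0.32 M; second substrate 0.53 M; precatalyst 0.53 mM; run made earlier
- flask: starting material 0.53 M; coupling partner 0.636 M; second substrate 0.530 M; precatalyst 0.53 mM; time 2.5 d

- theta (time / h: starting material / %, target / %): 5.00: 94.8, 5.8; 10.0: 85.4, 14.0; 15.0: 77.6, 21.5; 20.0: 73.1, 27.7

(scatter of a reading: 0.5 percentage points)



- the species that holds most of what was charged as starting material, at 2.5 d (starting material / target)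
- the largest share itself, whichever of these holds it, in percent of the starting material charged

2. Divide the rate of [coupling partner] loss by the rate of [target] gain and time drops out, leaving the partner cost of one target. This flask has 1.20 partner equivalents, charged [coupling partner] over charged [starting material], and the theta run had 0.604. Your rule: the target share cannot pass equivalents divided by cost. At cost 1, the theta run has the partner as limiting reagent, but this flask does not, since its equivalents exceed one.

3. How fast? At the theta run's late pace, target gains half the charge in 40.3 h, less than the 60 h available. So I expect target to hold most.

4. Objection: the second substrate, charged equally, may spend partner too. An even competition means cost 2, with ceilings of 30.2% for the theta run and 60.0% for this flask. But the theta run reached 27.7% after gaining 6.2 percentage points in its last interval, more than the 2.5 points still below that ceiling. I therefore put the cost between 1 and 2, and this flask's ceiling above 60.0%.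

5. The forecast says target at 78%, “though the order is not well determined from this single run”.

6. The flask gives target at 72.8%.

    starting material + coupling partner + catalyst → catalyst + target (k = 0.128 M⁻² s⁻¹)
    precatalyst ⇌ catalyst (K = 1.00, k = 2.17 × 10⁻⁵ s⁻¹)
    second substrate + coupling partner + catalyst → catalyst + second product (k = 0.0445 M⁻² s⁻¹)

The shrinking supply of coupling partner is the main reason for the shortfall: without that shrinkage, this flask gives 98.4% target instead of 72.8%. With 9.0% of the partner left, its 1.20 equivalents work out at a cost of 1.50 per target. The neighbour charged with 2.1 M of second substrate has the same equivalents but keeps 0.22% of its partner and reaches 45.1% target, a cost of 2.65.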